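The numbers in the tables are calculated from invented constants; the scatter is artificial.

I wanted to know how target stood against other capture product in this flask, early, at a day and at the end.

| setting | green | blue | flask |
|---|---|---|---|
| starting material | 1.5 M | 1.5 M | 1.5 M |
| first nucleophile | 0.67 equiv | 1.5 equiv | 1.00 equiv |
| second nucleophile | 0.60 equiv | 0.60 equiv | 0.600 equiv |
| remark | run made earlier | run made earlier |  |
| time |  |  | 15 d |

- green (time / d: target / %, other capture product / %, starting material / %): 1.67: 8, 14, 38; 4.00: 2, 20, 11; 5.00: 7, 23, 6; 8.00: 5, 24, 0; 10.0: 3, 26, 0
- blue (time / d: target / %, other capture product / %, starting material / %): 0.625: 7, 5, 71; 1.25: 9, 7, 47; 2.50: 9, 9, 23; 5.00: 8, 13, 4; 10.0: 6, 11, 0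

(scatter of a reading: 1.5 percentage points)

- ratio of target to other capture product at 2.0 h
- ratio of target to other capture product at 25 h
- ratio of target to other capture product at 15 d



1. I called the gap whatever the three readings did not account for. In the blue run at 10.0 d it read 83.0%. I assumed that each lost target took one starting material with it, so half the gap was target made and lost.
2. That blue reading then gave 4.32 target made per other capture product. Dividing by [first nucleophile]/[second nucleophile] as charged gave a selectivity factor of 1.73, a reading that carries the scatter of 1.5 percentage points. For this flask it gave the made ratio, target made per other capture product made, lost target counted: 2.88.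
3. Fastest rung: the blue readings put the half-life of starting material near 1.15 d. 2.0 h is much shorter than that, but that half-life belongs to starting material and is not a clock for target, and I had no reading so early to show how fast target goes. So I wrote down a ratio near 2.88, counting no lost target, as a first figure.
4. Middle rung: over days, starting material and target meet, and the gap grows. I had no sharper number for 25 h.
5. Slowest rung: once starting material reads zero, the flask stands still. The charge equals target left, plus other capture product, plus twice the lost target. Target left plus lost target is the made ratio times other capture product. Taking target left as 4.50%, the mean of the last readings, other capture product ends at 15.5%, a ratio of 0.291.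
6. The forecast gave 1.1, 0.9 and 0.22: “The ratio then drifts down, because the target slowly decays or converts”. My two ends stood higher.
7. The flask gave 2.72, 0.901 and 0.401.

    first nucleophile + intermediate → target (k = 1.20 M⁻¹ h⁻¹)
    starting material → intermediate (k = 0.0150 h⁻¹)
    second nucleophile + intermediate → other capture product (k = 0.640 M⁻¹ h⁻¹)
    starting material + target → side product (k = 0.110 M⁻¹ h⁻¹)

At 1.13 d in this flask, starting material went 1.4 times as fast to intermediate as into the step with target, and the flask ended with 77.0% side product, a figure in which each side product counts two. Its made ratio at the end was 2.75, against my 2.88, and the neighbour flask charged with 0.90 M of starting material, at the same equivalents, ended at 2.73.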